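## Retrosynthetic overview
1. The two free OH groups on the central ring are former quinone carbonyls. The target therefore comes from a 2,5-diacyloxy-3,6-diaryl-1,4-benzoquinone by one hydrogenation, which reduces the quinone and removes all benzyl groups.
2. The mixed diester comes from atromentin 4',4''-dibenzyl ether, 3-phenylpropanoyl chloride and (S)-3-(benzyloxy)butanoyl chloride. The stereocentre is bought as ethyl (S)-3-hydroxybutanoate.
3. Key disconnection: both aryl–quinone C–C bonds are cut at once. This gives the bis(phenyliodonium) ylide of 2,5-dihydroxy-1,4-benzoquinone, in which I(III) makes the normally nucleophilic enol carbons electrophilic (a double enolonium equivalent), plus two para C–H nucleophiles (benzyl phenyl ether).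
4. No ring is built. The central ring is bought as the dihydroxyquinone and the outer rings as benzyl phenyl ether, and the central ring becomes aromatic only in the last step.

Assumption: the structure is taken as drawn, with (S) at C-3 of the hydroxybutanoyl group and the two esters para on the central ring, and ethyl (S)-3-hydroxybutanoate is bought at ≥98% ee.

## Route

Step 1
Reactants: 1 2,5-dihydroxy-1,4-benzoquinone
Product: 2 2,5-dioxido-3,6-bis(phenyliodonio)-1,4-benzoquinone (bis-ylide)
Conditions: PhI(OAc)2 (2.1 equiv), CH2Cl2, 0 °C → rt, dark; filter, wash with CH2Cl2/Et2O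
Reagents that add atoms: (diacetoxyiodo)benzene, CC(=O)OI(OC(C)=O)c1ccccc1
Why: This is iodonium ylide formation, in which the two enol carbons of the vinylogous acid attack I(III) and lose AcOH as other 2-hydroxyquinones and 1,3-dicarbonyls do, and the zwitterion precipitates free of the nucleophilic AcOH.

Step 2
Reactants: 2 bis-ylide; 3 benzyl phenyl ether (8 equiv)
Product: 5 2,5-bis[4-(benzyloxy)phenyl]-3,6-dihydroxy-1,4-benzoquinone, via mono-aryl mono-ylide 4 (not isolated)
Conditions: BF3·OEt2 (0.5 equiv), CH2Cl2/HFIP 9:1, −20 °C → rt, dark; aqueous wash, triturate with hexane/Et2O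
Reagents that add atoms: none
Why: Proposed new method: BF3 (and the proton regenerated in each turnover) binds the oxido oxygen, so each C–I(III) carbon, normally a nucleophilic enol carbon, becomes an enolonium-type electrophile that the para carbon of the aryl ether attacks by addition–elimination/SEAr with PhI as hypernucleofuge, the bulky iodonio-quinone favouring para attack; the closest known reaction type is the BF3-mediated single arylation of the phenyliodonium ylide of 2-hydroxy-1,4-naphthoquinone by methoxyarenes, run here twice on one ring.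

Step 3
Reactants: 6 ethyl (S)-3-hydroxybutanoate
Product: 7 ethyl (S)-3-(benzyloxy)butanoate
Conditions: BnOC(=NH)CCl3 (1.5 equiv), TfOH (5 mol %), cyclohexane/CH2Cl2 2:1, 0 °C → rt
Reagents that add atoms: benzyl 2,2,2-trichloroacetimidate, N=C(OCc1ccccc1)C(Cl)(Cl)Cl
Why: Acid-catalysed trichloroacetimidate O-benzylation alkylates the oxygen without base, so the C–O bond at the stereocentre is untouched (S retained) and no β-elimination occurs.

Step 4
Reactants: 7 ethyl (S)-3-(benzyloxy)butanoate
Product: 8 (S)-3-(benzyloxy)butanoic acid
Conditions: LiOH·H2O (2 equiv), THF/H2O 3:1, 0 °C → rt; 1 M HCl to pH 2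
Reagents that add atoms: lithium hydroxide, [Li+].[OH-]
Why: This is a plain saponification in which the β-stereocentre cannot epimerise and the low temperature suppresses E1cB loss of benzyl alcohol.

Step 5
Reactants: 5 2,5-bis[4-(benzyloxy)phenyl]-3,6-dihydroxy-1,4-benzoquinone; 9 3-phenylpropanoyl chloride; 8 (S)-3-(benzyloxy)butanoic acid
Product: 12 2,5-bis[4-(benzyloxy)phenyl]-3,6-dioxo-4-[(3-phenylpropanoyl)oxy]cyclohexa-1,4-dien-1-yl (3S)-3-(benzyloxy)butanoate, via monoester 10 (not isolated), via acid chloride 11 (not isolated)
Conditions: flask A: 8, (COCl)2 (1.2 equiv), cat. DMF, CH2Cl2, 0 °C → rt, strip volatiles. Flask B: 5, Et3N (2.2 equiv), CH2Cl2, −78 °C, 9 (1.0 equiv, slow); then 11 (1.3 equiv), −78 → 0 °C; cold citric acid wash, fast SiO2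
Reagents that add atoms: oxalyl chloride, O=C(Cl)C(=O)Cl (supplies only the Cl of intermediate 11)
Why: This is sequential O-acylation of a hydroxyquinone with acid chlorides, in which the dianion of 5 is more nucleophilic than the mono-anion of 10 so one equivalent of 9 stops mainly at 10, C-acylation is blocked by the aryl groups, the para-quinone diester is the stable isomer, and the three possible diesters differ in ether content and separate on silica (at least the statistical 50% of 12).

Step 6
Reactants: 12 mixed diester quinone
Product: 13 CNP0296884.1, 4-{[(3S)-3-hydroxybutanoyl]oxy}-2,5-dihydroxy-3,6-bis(4-hydroxyphenyl)phenyl 3-phenylpropanoate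
Conditions: H2 (1 atm), Pd(OH)2/C (20 wt %), degassed EtOAc, rt; filter under Ar, no base
Reagents that add atoms: none
Why: Catalytic hydrogenation reduces the quinone to the hydroquinone, turning the carbonyls into the two free OH groups para to each other, and hydrogenolysis cleaves only the three O–CH2Ph bonds, so the esters and the (S) centre are untouched and neutral medium keeps 1,2-acyl shift slow.

## Compound list
1 | 2,5-dihydroxy-1,4-benzoquinone | OC1=CC(=O)C(O)=CC1=O | starting material
2 | 2,5-dioxido-3,6-bis(phenyliodonio)-1,4-benzoquinone | [O-]C1=C([I+]c2ccccc2)C(=O)C([O-])=C([I+]c2ccccc2)C1=O | intermediate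
3 | benzyl phenyl ether | C(Oc1ccccc1)c1ccccc1 | starting material
4 | 3-[4-(benzyloxy)phenyl]-2-hydroxy-5-oxido-6-(phenyliodonio)-1,4-benzoquinone | OC1=C(c2ccc(OCc3ccccc3)cc2)C(=O)C([O-])=C([I+]c2ccccc2)C1=O | intermediate (not isolated)
5 | 2,5-bis[4-(benzyloxy)phenyl]-3,6-dihydroxy-1,4-benzoquinone (atromentin 4',4''-dibenzyl ether) | OC1=C(c2ccc(OCc3ccccc3)cc2)C(=O)C(O)=C(c2ccc(OCc3ccccc3)cc2)C1=O | intermediate
6 | ethyl (S)-3-hydroxybutanoate | C[C@H](O)CC(=O)OCC | starting material
7 | ethyl (S)-3-(benzyloxy)butanoate | C[C@H](OCc1ccccc1)CC(=O)OCC | intermediate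
8 | (S)-3-(benzyloxy)butanoic acid | C[C@H](OCc1ccccc1)CC(=O)O | intermediate
9 | 3-phenylpropanoyl chloride | O=C(Cl)CCc1ccccc1 | starting material
10 | 2,5-bis[4-(benzyloxy)phenyl]-4-hydroxy-3,6-dioxocyclohexa-1,4-dien-1-yl 3-phenylpropanoate | O=C(CCc1ccccc1)OC1=C(c2ccc(OCc3ccccc3)cc2)C(=O)C(O)=C(c2ccc(OCc3ccccc3)cc2)C1=O | intermediate (not isolated)
11 | (S)-3-(benzyloxy)butanoyl chloride | C[C@H](OCc1ccccc1)CC(=O)Cl | intermediate (not isolated)
12 | mixed diester quinone, (3S)-3-(benzyloxy)butanoate / 3-phenylpropanoate of 5 | C[C@H](OCc1ccccc1)CC(=O)OC1=C(c2ccc(OCc3ccccc3)cc2)C(=O)C(OC(=O)CCc2ccccc2)=C(c2ccc(OCc3ccccc3)cc2)C1=O | intermediate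
13 | CNP0296884.1 | C[C@H](O)CC(=O)Oc1c(O)c(-c2ccc(O)cc2)c(OC(=O)CCc2ccccc2)c(O)c1-c1ccc(O)cc1 | target

## Step count and risks
Total steps: 6.
Longest linear sequence: 4 (steps 1, 2, 5, 6; the branch 3, 4, 5, 6 is equally long).

**Step 2 (double enolonium arylation).**
- Risks: benzyl phenyl ether is only as nucleophilic as anisole. The ylide may instead shift phenyl from I to O, contract the ring, or give ortho isomers.
- Fallback: it sets out from 2 and comes back at 5.
- The I(III)-activated carbon stays the electrophile, but both bonds are made by Pd(0) cross-coupling with purchased 4-(benzyloxy)phenylboronic acid (2.5 equiv, Pd(OAc)2/PPh3 5 mol %, DME/H2O, rt).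
- The sequence is oxidative addition into the quinonyl–I(III) bond, transmetalation and reductive elimination.
- The coupling is ipso-specific and needs no Lewis acid.
- New compounds on this path: none F0.

**Step 5 (one-pot unsymmetrical diacylation).**
- Risks: the selectivity may not exceed the statistical value, the acyl groups may scramble, and the three labile vinylogous anhydrides may be hard to separate.
- Fallback: it sets out from 5 and comes back at 10.
- First, 5 is acylated exhaustively with 9 (2.5 equiv, Et3N, CH2Cl2) to the neutral symmetric bis(3-phenylpropanoate) F1.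
- Exactly one ester is then removed with NaOMe (1.0 equiv, THF/MeOH, −40 °C).
- The first cleavage leaves an oxidoquinone anion whose charge shuts down the second cleavage, so selectivity is set by charge and not by statistics.
- After acidification 10 is isolated and acylated with 11 as in step 5.

**Step 6 (global hydrogenolysis).**
- Risks: the secondary benzyl ether cleaves slowly. A long contact time invites 1,2-acyl migration on the catechol monoester units, and the product can re-oxidise in air.
- Fallback: it sets out from 12 and comes back at 13.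
- The quinone alone is reduced with aqueous Na2S2O4 (EtOAc/H2O, rt) to the tri-O-benzyl hydroquinone F2.
- All three benzyl ethers are then removed without metal or hydrogen, using BCl3/pentamethylbenzene (CH2Cl2, −78 °C, minutes; quench cold).
- This is a Lewis-acid debenzylation with a cation scavenger, and it tolerates the esters.

## Further compounds
F0 | step 2 | none | none
F1 | step 5 | 2,5-bis[4-(benzyloxy)phenyl]-3,6-dioxocyclohexa-1,4-diene-1,4-diyl bis(3-phenylpropanoate) | O=C(CCc1ccccc1)OC1=C(c2ccc(OCc3ccccc3)cc2)C(=O)C(OC(=O)CCc2ccccc2)=C(c2ccc(OCc3ccccc3)cc2)C1=O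
F2 | step 6 | 4-{[(3S)-3-(benzyloxy)butanoyl]oxy}-3,6-bis[4-(benzyloxy)phenyl]-2,5-dihydroxyphenyl 3-phenylpropanoate | C[C@H](OCc1ccccc1)CC(=O)Oc1c(O)c(-c2ccc(OCc3ccccc3)cc2)c(OC(=O)CCc2ccccc2)c(O)c1-c1ccc(OCc2ccccc2)cc1
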